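**Plan**

- Retrosynthetic cuts, in order: the six O–benzyl bonds; the C3(flavone)–C6(flavan) aryl–aryl bond (Negishi); the O1–C8a aryl ether bond of the chromane (tethered alkoxide onto an aryne); the C2 carbinol C–H and the C3–C4 bond of the three-carbon chain (transfer hydrogenation, Claisen–Schmidt).
- Forward: ring A aldehyde + ring B methyl ketone → chalcone → S carbinol → pyran ring closed on the aryne → union at C6 with 3-iodo-tri-O-benzylapigenin → global debenzylation.
- Stereochemistry: the only stereocentre, C2, is set by catalyst-controlled asymmetric transfer hydrogenation of the aryl ketone; no later step breaks a bond at C2.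
- Enabling feature: in flavan ring A, C8a is meta to both oxygens (C5–O, C7–O), its neighbour C8 is ortho/para to them, and C6 lies between them. Dibromination therefore puts Br on C8 and C6. The C8 bromide (ortho H at C8a) becomes an aryne whose only tether-reachable terminus is C8a; the C6 bromide (no ortho H) survives as the coupling handle. One event thus installs O1, fixes the 6- versus 8-linkage, leaves C2 intact and removes its own activating group.

Key step: step 4

Remark: the structure defines only C2; the hindered flavone–flavan axis is treated as stereochemically unassigned and no control of it is planned.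

**Route**

Step 1
Reactants: 1 3,5-dibromo-2,4-dihydroxybenzaldehyde
Product: 2 2,4-bis(benzyloxy)-3,5-dibromobenzaldehyde
Conditions: BnBr (2.5 equiv), K2CO3, DMF, 60 °C
Reagents that add atoms: benzyl bromide, BrCc1ccccc1
Why: Williamson etherification, in which both phenoxides formed by K2CO3 displace bromide from benzyl bromide; the hindered, hydrogen-bonded 2-OH needs the warm dipolar medium.

Step 2
Reactants: 2 2,4-bis(benzyloxy)-3,5-dibromobenzaldehyde; 3 1-[4-(benzyloxy)phenyl]ethan-1-one
Product: 4 (E)-3-[2,4-bis(benzyloxy)-3,5-dibromophenyl]-1-[4-(benzyloxy)phenyl]prop-2-en-1-one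
Conditions: KOH, EtOH/THF, rt
Reagents that add atoms: none
Why: Claisen–Schmidt condensation, in which the enolate of methyl ketone 3 adds to the non-enolisable aldehyde 2 and E1cB dehydration should give the thermodynamically preferred E enone.

Step 3
Reactants: 4 (E)-3-[2,4-bis(benzyloxy)-3,5-dibromophenyl]-1-[4-(benzyloxy)phenyl]prop-2-en-1-one
Product: 6 (1S)-3-[2,4-bis(benzyloxy)-3,5-dibromophenyl]-1-[4-(benzyloxy)phenyl]propan-1-ol, via saturated ketone 5 (not isolated)
Conditions: RuCl[(S,S)-TsDPEN](p-cymene) (2 mol %), HCO2H/Et3N (5:2), DMF, 40 °C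
Reagents that add atoms: none
Why: Noyori–Ikariya asymmetric transfer hydrogenation used as a tandem 1,4-/1,2-reduction of a chalcone: the ruthenium hydride first saturates the enone C=C to ketone 5 and then reduces the aryl ketone through the six-membered outer-sphere transition state, in which the CH/π contact between the p-cymene ligand and the 4-benzyloxyphenyl ring should make the (S,S)-catalyst deliver hydride to the face that gives the S carbinol, while aryl bromides and benzyl ethers are inert.

Step 4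
Reactants: 6 (1S)-3-[2,4-bis(benzyloxy)-3,5-dibromophenyl]-1-[4-(benzyloxy)phenyl]propan-1-ol
Product: 9 (2S)-5,7-bis(benzyloxy)-2-[4-(benzyloxy)phenyl]-6-bromochromane, via aryne lithium alkoxide 7 (not isolated), via 8-lithiochromane 8 (not isolated)
Conditions: LiTMP (lithium 2,2,6,6-tetramethylpiperidide, 3 equiv), THF (0.02 M), −78 to −30 °C; cold quench with aq. NH4Cl
Reagents that add atoms: none
Why: LiTMP deprotonates the hydroxyl and then, assisted by the neighbouring lithium alkoxide, the only ring hydrogen of the dibromoarene (ortho to the C5' bromine); loss of LiBr gives aryne 7, whose tethered alkoxide adds to the proximal aryne carbon to give aryllithium 8, which is protonated on quench to 9. The closest known reaction type is the intramolecular addition of a tethered alkoxide to a benzyne generated from a haloarene with a lithium amide (aryne ring closure to chromans, a cine-substitution). The pyran ring closes in a 6-exo-dig sense on the in-plane π bond of the aryne, the carbinol oxygen becoming O1 and the attacked carbon C8a. No new stereocentre arises; C2 keeps the S configuration set in step 3 because the bond formed is the aryl–oxygen bond and no bond at the carbinol carbon is broken, which avoids the p-quinone-methide ionisation that threatens closures at the benzylic carbon. The step needs discrimination between the two bromines and between the two aryne termini: only the C5' bromine has an ortho hydrogen (the C3' bromine lies between two benzyloxy groups and cannot eliminate), only the terminus ortho to the chain is within reach of the three-atom tether, and the adjacent benzyloxy group polarises the aryne in the same sense so that the carbanion of 8 sits between two oxygens. Exchange of the surviving bromine with aryllithium 8 should be held back by low temperature, high dilution and the cold quench, so that this bromine ends at C6 and fixes the 6-linkage.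

Step 5
Reactants: 10 apigenin (5,7-dihydroxy-2-(4-hydroxyphenyl)-4H-chromen-4-one)
Product: 11 5,7-bis(benzyloxy)-2-[4-(benzyloxy)phenyl]-4H-chromen-4-one
Conditions: BnBr (4 equiv), K2CO3, DMF, 80 °C
Reagents that add atoms: benzyl bromide, BrCc1ccccc1
Why: Williamson etherification of all three phenols, the chelated 5-OH being alkylated last and only in warm DMF with excess benzyl bromide.

Step 6
Reactants: 11 5,7-bis(benzyloxy)-2-[4-(benzyloxy)phenyl]-4H-chromen-4-one
Product: 13 5,7-bis(benzyloxy)-2-[4-(benzyloxy)phenyl]-3-iodo-4H-chromen-4-one, via 3-lithioflavone 12 (not isolated)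
Conditions: LDA (lithium diisopropylamide), THF, −78 °C; then I2, −78 °C to rt
Reagents that add atoms: iodine, II
Why: Directed deprotonation of a flavone at C3, its only vinylic C–H, flanked by the carbonyl and the ring oxygen-bearing C2, followed by electrophilic iodination of vinyllithium 12, which places the halogen at C3 and not on the electron-rich ring A.

Step 7
Reactants: 9 (2S)-5,7-bis(benzyloxy)-2-[4-(benzyloxy)phenyl]-6-bromochromane; 13 5,7-bis(benzyloxy)-2-[4-(benzyloxy)phenyl]-3-iodo-4H-chromen-4-one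
Product: 16 5,7-bis(benzyloxy)-2-[4-(benzyloxy)phenyl]-3-{(2S)-5,7-bis(benzyloxy)-2-[4-(benzyloxy)phenyl]chroman-6-yl}-4H-chromen-4-one, via chroman-6-yllithium 14 (not isolated), via chroman-6-ylzinc chloride 15 (not isolated)
Conditions: 9, n-BuLi, THF, −78 °C; ZnCl2, −78 °C to rt; then 13, Pd2(dba)3 (2.5 mol %), SPhos (10 mol %), THF/NMP, 65 °C
Reagents that add atoms: none
Why: Negishi coupling, in which bromine–lithium exchange gives 14, ZnCl2 gives arylzinc 15, and the zerovalent palladium/SPhos catalyst inserts into the C3–I bond of the vinylogous acyl iodide 13, transmetalates and reductively eliminates; a 2,6-dialkoxyarylzinc with a bulky biarylphosphine is the established combination for doubly ortho-substituted couplings.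

Step 8
Reactants: 16 5,7-bis(benzyloxy)-2-[4-(benzyloxy)phenyl]-3-{(2S)-5,7-bis(benzyloxy)-2-[4-(benzyloxy)phenyl]chroman-6-yl}-4H-chromen-4-one
Product: 17 3-[(2S)-5,7-dihydroxy-2-(4-hydroxyphenyl)-3,4-dihydro-2H-chromen-6-yl]-5,7-dihydroxy-2-(4-hydroxyphenyl)-4H-chromen-4-one
Conditions: H2 (1 atm), Pd(OH)2/C, THF/MeOH, rt
Reagents that add atoms: none
Why: Catalytic hydrogenolysis of the six aryl benzyl ethers under neutral conditions, in which the tetrasubstituted chromone C2=C3 bond and the cyclic benzylic ether O1–C2 should react much more slowly, so that C2 is untouched when hydrogen uptake is stopped after debenzylation.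

**Compound list**

1 | 3,5-dibromo-2,4-dihydroxybenzaldehyde | O=Cc1cc(Br)c(O)c(Br)c1O | starting material
2 | 2,4-bis(benzyloxy)-3,5-dibromobenzaldehyde | O=Cc1cc(Br)c(OCc2ccccc2)c(Br)c1OCc1ccccc1 | intermediate
3 | 1-[4-(benzyloxy)phenyl]ethan-1-one | CC(=O)c1ccc(OCc2ccccc2)cc1 | starting material
4 | (E)-3-[2,4-bis(benzyloxy)-3,5-dibromophenyl]-1-[4-(benzyloxy)phenyl]prop-2-en-1-one | O=C(/C=C/c1cc(Br)c(OCc2ccccc2)c(Br)c1OCc1ccccc1)c1ccc(OCc2ccccc2)cc1 | intermediate
5 | 3-[2,4-bis(benzyloxy)-3,5-dibromophenyl]-1-[4-(benzyloxy)phenyl]propan-1-one | O=C(CCc1cc(Br)c(OCc2ccccc2)c(Br)c1OCc1ccccc1)c1ccc(OCc2ccccc2)cc1 | intermediate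
6 | (1S)-3-[2,4-bis(benzyloxy)-3,5-dibromophenyl]-1-[4-(benzyloxy)phenyl]propan-1-ol | O[C@@H](CCc1cc(Br)c(OCc2ccccc2)c(Br)c1OCc1ccccc1)c1ccc(OCc2ccccc2)cc1 | intermediate
7 | lithium (1S)-1-[4-(benzyloxy)phenyl]-3-[2,4-bis(benzyloxy)-3-bromo-5,6-didehydrophenyl]propan-1-olate (aryne) | [Li]O[C@@H](CCC1=C(OCc2ccccc2)C(Br)=C(OCc2ccccc2)C#C1)c1ccc(OCc2ccccc2)cc1 | intermediate
8 | [(2S)-5,7-bis(benzyloxy)-2-[4-(benzyloxy)phenyl]-6-bromochroman-8-yl]lithium | Brc1c(OCc2ccccc2)c([Li])c2c(c1OCc1ccccc1)CC[C@@H](c1ccc(OCc3ccccc3)cc1)O2 | intermediate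
9 | (2S)-5,7-bis(benzyloxy)-2-[4-(benzyloxy)phenyl]-6-bromochromane | Brc1c(OCc2ccccc2)cc2c(c1OCc1ccccc1)CC[C@@H](c1ccc(OCc3ccccc3)cc1)O2 | intermediate
10 | apigenin, 5,7-dihydroxy-2-(4-hydroxyphenyl)-4H-chromen-4-one | O=c1cc(-c2ccc(O)cc2)oc2cc(O)cc(O)c12 | starting material
11 | 5,7-bis(benzyloxy)-2-[4-(benzyloxy)phenyl]-4H-chromen-4-one | O=c1cc(-c2ccc(OCc3ccccc3)cc2)oc2cc(OCc3ccccc3)cc(OCc3ccccc3)c12 | intermediate
12 | {5,7-bis(benzyloxy)-2-[4-(benzyloxy)phenyl]-4-oxo-4H-chromen-3-yl}lithium | O=c1c([Li])c(-c2ccc(OCc3ccccc3)cc2)oc2cc(OCc3ccccc3)cc(OCc3ccccc3)c12 | intermediate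
13 | 5,7-bis(benzyloxy)-2-[4-(benzyloxy)phenyl]-3-iodo-4H-chromen-4-one | O=c1c(I)c(-c2ccc(OCc3ccccc3)cc2)oc2cc(OCc3ccccc3)cc(OCc3ccccc3)c12 | intermediate
14 | [(2S)-5,7-bis(benzyloxy)-2-[4-(benzyloxy)phenyl]chroman-6-yl]lithium | [Li]c1c(OCc2ccccc2)cc2c(c1OCc1ccccc1)CC[C@@H](c1ccc(OCc3ccccc3)cc1)O2 | intermediate
15 | chloro[(2S)-5,7-bis(benzyloxy)-2-[4-(benzyloxy)phenyl]chroman-6-yl]zinc | Cl[Zn]c1c(OCc2ccccc2)cc2c(c1OCc1ccccc1)CC[C@@H](c1ccc(OCc3ccccc3)cc1)O2 | intermediate
16 | 5,7-bis(benzyloxy)-2-[4-(benzyloxy)phenyl]-3-{(2S)-5,7-bis(benzyloxy)-2-[4-(benzyloxy)phenyl]chroman-6-yl}-4H-chromen-4-one | O=c1c(-c2c(OCc3ccccc3)cc3c(c2OCc2ccccc2)CC[C@@H](c2ccc(OCc4ccccc4)cc2)O3)c(-c2ccc(OCc3ccccc3)cc2)oc2cc(OCc3ccccc3)cc(OCc3ccccc3)c12 | intermediate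
17 | 3-[(2S)-5,7-dihydroxy-2-(4-hydroxyphenyl)-3,4-dihydro-2H-chromen-6-yl]-5,7-dihydroxy-2-(4-hydroxyphenyl)-4H-chromen-4-one | O=c1c(-c2c(O)cc3c(c2O)CC[C@@H](c2ccc(O)cc2)O3)c(-c2ccc(O)cc2)oc2cc(O)cc(O)c12 | target

**Step count and risks**

Total step count: 8. Longest linear sequence: 6 steps (steps 1, 2, 3, 4, 7, 8).

Steps most likely to fail:

1. Step 4. The process at risk is bromine–lithium exchange between aryllithium 8 (or the ring-lithiated precursor) and the remaining hindered bromide of a second molecule. This would scramble or remove the coupling handle; amide-induced rearrangement of a benzyl ether is a lesser concern. The fallback replaces the handle by chlorine, which neither eliminates nor exchanges, and inverts the polarity of the later union. It sets out from ketone 3 and comes back to the route at 16.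
   - Commercial 5-bromo-2,4-dihydroxybenzaldehyde F1 is chlorinated with N-chlorosuccinimide (MeCN, rt) at C3, its only activated free position, to give 5-bromo-3-chloro-2,4-dihydroxybenzaldehyde F2.
   - F2 is benzylated (BnBr, K2CO3, DMF) to 2,4-bis(benzyloxy)-5-bromo-3-chlorobenzaldehyde F3.
   - F3 is condensed with 3 (KOH, EtOH/THF) to (E)-3-[2,4-bis(benzyloxy)-5-bromo-3-chlorophenyl]-1-[4-(benzyloxy)phenyl]prop-2-en-1-one F4.
   - F4 is reduced as in step 3, through 3-[2,4-bis(benzyloxy)-5-bromo-3-chlorophenyl]-1-[4-(benzyloxy)phenyl]propan-1-one F5, to (1S)-3-[2,4-bis(benzyloxy)-5-bromo-3-chlorophenyl]-1-[4-(benzyloxy)phenyl]propan-1-ol F6.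
   - LiTMP in THF should then lead through the chloro aryne lithium alkoxide F7 and [(2S)-5,7-bis(benzyloxy)-2-[4-(benzyloxy)phenyl]-6-chlorochroman-8-yl]lithium F8 to (2S)-5,7-bis(benzyloxy)-2-[4-(benzyloxy)phenyl]-6-chlorochromane F9.
   - Because F9 cannot be lithiated by exchange, 3-lithioflavone 12 (from 11 and LDA) is transmetalated with ZnCl2 to {5,7-bis(benzyloxy)-2-[4-(benzyloxy)phenyl]-4-oxo-4H-chromen-3-yl}zinc chloride F10. F10 is coupled with F9 in a Negishi reaction (Pd2(dba)3, XPhos, THF/NMP, 80 °C) to give 16.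

2. Step 7. The process at risk is slow transmetalation and reductive elimination at two doubly flanked carbons, so that arylzinc 15 is lost to protonation or homocoupling and 13 to reduction. The fallback replaces the zinc nucleophile by an isolable boron nucleophile and base-mediated transmetalation (Suzuki–Miyaura coupling). It sets out from 9 and comes back at 16.
   - Aryllithium 14 (from 9 and n-BuLi, −78 °C) is quenched with 2-isopropoxy-4,4,5,5-tetramethyl-1,3,2-dioxaborolane to give 2-[(2S)-5,7-bis(benzyloxy)-2-[4-(benzyloxy)phenyl]chroman-6-yl]-4,4,5,5-tetramethyl-1,3,2-dioxaborolane F11.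
   - F11 is purified and coupled with 13 (Pd(OAc)2, SPhos, K3PO4, toluene/H2O, 90 °C) to give 16.

3. Step 3. The processes at risk are stalling of the 1,4-reduction, carbonyl reduction running ahead to an allylic alcohol that is not reduced further, and weak facial selectivity at the electron-rich ketone. The fallback separates the two reductions and uses a different source of asymmetry. It sets out from 4 and comes back at 6; no compound outside the list is made (F0).
   - The C=C bond of 4 is hydrogenated chemoselectively (H2, RhCl(PPh3)3, benzene/EtOH, rt) and ketone 5 is isolated.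
   - Ketone 5 is reduced by Corey–Bakshi–Shibata reduction ((R)-2-methyl-CBS-oxazaborolidine, BH3·SMe2, THF, −20 °C), which should give the S alcohol 6.

Further compounds
F1 | step 4 | 5-bromo-2,4-dihydroxybenzaldehyde | O=Cc1cc(Br)c(O)cc1O
F2 | step 4 | 5-bromo-3-chloro-2,4-dihydroxybenzaldehyde | O=Cc1cc(Br)c(O)c(Cl)c1O
F3 | step 4 | 2,4-bis(benzyloxy)-5-bromo-3-chlorobenzaldehyde | O=Cc1cc(Br)c(OCc2ccccc2)c(Cl)c1OCc1ccccc1
F4 | step 4 | (E)-3-[2,4-bis(benzyloxy)-5-bromo-3-chlorophenyl]-1-[4-(benzyloxy)phenyl]prop-2-en-1-one | O=C(/C=C/c1cc(Br)c(OCc2ccccc2)c(Cl)c1OCc1ccccc1)c1ccc(OCc2ccccc2)cc1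
F5 | step 4 | 3-[2,4-bis(benzyloxy)-5-bromo-3-chlorophenyl]-1-[4-(benzyloxy)phenyl]propan-1-one | O=C(CCc1cc(Br)c(OCc2ccccc2)c(Cl)c1OCc1ccccc1)c1ccc(OCc2ccccc2)cc1
F6 | step 4 | (1S)-3-[2,4-bis(benzyloxy)-5-bromo-3-chlorophenyl]-1-[4-(benzyloxy)phenyl]propan-1-ol | O[C@@H](CCc1cc(Br)c(OCc2ccccc2)c(Cl)c1OCc1ccccc1)c1ccc(OCc2ccccc2)cc1
F7 | step 4 | lithium (1S)-1-[4-(benzyloxy)phenyl]-3-[2,4-bis(benzyloxy)-3-chloro-5,6-didehydrophenyl]propan-1-olate (aryne) | [Li]O[C@@H](CCC1=C(OCc2ccccc2)C(Cl)=C(OCc2ccccc2)C#C1)c1ccc(OCc2ccccc2)cc1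
F8 | step 4 | [(2S)-5,7-bis(benzyloxy)-2-[4-(benzyloxy)phenyl]-6-chlorochroman-8-yl]lithium | Clc1c(OCc2ccccc2)c([Li])c2c(c1OCc1ccccc1)CC[C@@H](c1ccc(OCc3ccccc3)cc1)O2
F9 | step 4 | (2S)-5,7-bis(benzyloxy)-2-[4-(benzyloxy)phenyl]-6-chlorochromane | Clc1c(OCc2ccccc2)cc2c(c1OCc1ccccc1)CC[C@@H](c1ccc(OCc3ccccc3)cc1)O2
F10 | step 4 | {5,7-bis(benzyloxy)-2-[4-(benzyloxy)phenyl]-4-oxo-4H-chromen-3-yl}zinc chloride | O=c1c([Zn]Cl)c(-c2ccc(OCc3ccccc3)cc2)oc2cc(OCc3ccccc3)cc(OCc3ccccc3)c12
F11 | step 7 | 2-[(2S)-5,7-bis(benzyloxy)-2-[4-(benzyloxy)phenyl]chroman-6-yl]-4,4,5,5-tetramethyl-1,3,2-dioxaborolane | CC1(C)OB(OC1(C)C)c1c(OCc2ccccc2)cc2c(c1OCc1ccccc1)CC[C@@H](c1ccc(OCc3ccccc3)cc1)O2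
F0 | step 3 | none | none
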